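**Strategy**

Everything rests on cutting the aryl ketone bond C4–C4a of the chromanone. In the open precursor, a (3S)-3-aryloxy-3-arylpropanoic acid, ring A is a 3,5-bis(MOM-oxy)phenyl ether carrying the lavandulyl group at the carbon para to O1 (C6 opposite C8a), so C4a and C8 are equivalent and the key intramolecular Friedel–Crafts acylation can give only the 6-lavandulyl chromanone. Ring B travels as its triacetate, which keeps it from competing as a nucleophile, prevents ionisation of the benzylic C2–O1 bond, and allows C2 to be set by aldol addition followed by Mitsunobu inversion. (R)-Lavandulol supplies the side-chain stereocentre through a Negishi coupling.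

Key step: step 10

Remark 1: (R)-(−)-lavandulol is taken as a purchasable chiral-pool alcohol. Its stereocentre is never touched; the change of descriptor from R to S on arylation is only a change of CIP priorities.
Remark 2: the silyl ketene thioacetal of step 7 is treated as a known reagent (available from S-ethyl thioacetate, LDA and TMSCl).

**Route**

Step 1
Reactants: 1 (R)-lavandulol
Product: 2 (2R)-1-iodo-5-methyl-2-(prop-1-en-2-yl)hex-4-ene
Conditions: I2, PPh3, imidazole, CH2Cl2, 0 °C to rt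
Reagents that add atoms: iodine, II
Why: Appel-type iodination of a primary alcohol, in which the stereocentre is β to the reacting carbon and is not involved.

Step 2
Reactants: 3 2-bromoresorcinol
Product: 4 2-bromo-1,3-bis(methoxymethoxy)benzene
Conditions: MOMCl, i-Pr2NEt, CH2Cl2, 0 °C to rt
Reagents that add atoms: chloromethyl methyl ether, COCCl
Why: Standard O-alkylation of both phenols to MOM acetals, which later serve as donor groups for the ring closure.

Step 3
Reactants: 4 2-bromo-1,3-bis(methoxymethoxy)benzene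
Product: 5 2-[4-bromo-3,5-bis(methoxymethoxy)phenyl]-4,4,5,5-tetramethyl-1,3,2-dioxaborolane
Conditions: [Ir(OMe)(cod)]2 (1.5 mol%), dtbpy (3 mol%), B2pin2, THF, 70 °C
Reagents that add atoms: bis(pinacolato)diboron, CC1(C)OB(OC1(C)C)B1OC(C)(C)C(C)(C)O1
Why: Sterically controlled iridium-catalysed C–H borylation should take place at C5, the only C–H without an ortho substituent, and aryl bromides are tolerated.

Step 4
Reactants: 2 (2R)-1-iodo-5-methyl-2-(prop-1-en-2-yl)hex-4-ene; 5 2-[4-bromo-3,5-bis(methoxymethoxy)phenyl]-4,4,5,5-tetramethyl-1,3,2-dioxaborolane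
Product: 7 2-{3,5-bis(methoxymethoxy)-4-[(2S)-5-methyl-2-(prop-1-en-2-yl)hex-4-en-1-yl]phenyl}-4,4,5,5-tetramethyl-1,3,2-dioxaborolane, via lavandulylzinc iodide 6 (not isolated)
Conditions: 2, Zn dust (activated with TMSCl and 1,2-dibromoethane), LiCl, THF, 35 °C; then 5, Pd2(dba)3 (2 mol%), RuPhos (8 mol%), THF/NMP, 50 °C
Reagents that add atoms: none
Why: Zinc insertion into the primary iodide followed by Negishi sp3–sp2 coupling with the di-ortho-substituted aryl bromide should proceed with the boronate inert in the absence of base and with the β-stereocentre untouched, since the bulky biarylphosphine favours reductive elimination over β-hydride elimination.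

Step 5
Reactants: 7 2-{3,5-bis(methoxymethoxy)-4-[(2S)-5-methyl-2-(prop-1-en-2-yl)hex-4-en-1-yl]phenyl}-4,4,5,5-tetramethyl-1,3,2-dioxaborolane
Product: 8 3,5-bis(methoxymethoxy)-4-[(2S)-5-methyl-2-(prop-1-en-2-yl)hex-4-en-1-yl]phenol
Conditions: 30% H2O2, aq NaOH, THF, 0 °C
Reagents that add atoms: hydrogen peroxide, OO
Why: Oxidation of the arylboronate by boron-to-oxygen aryl migration gives the phenol, and unactivated alkenes are inert to alkaline peroxide.

Step 6
Reactants: 9 2,4,6-trihydroxybenzaldehyde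
Product: 10 2-formylbenzene-1,3,5-triyl triacetate
Conditions: Ac2O, Et3N, DMAP (cat.), CH2Cl2, 0 °C to rt
Reagents that add atoms: acetic anhydride, CC(=O)OC(C)=O
Why: DMAP-catalysed O-acetylation converts the three donor hydroxyls into acceptor acetoxy groups.

Step 7
Reactants: 10 2-formylbenzene-1,3,5-triyl triacetate
Product: 12 S-ethyl (3R)-3-hydroxy-3-[2,4,6-tris(acetyloxy)phenyl]propanethioate, via trimethylsilyl aldolate 11 (not isolated)
Conditions: 1-(ethylsulfanyl)-1-(trimethylsilyloxy)ethene, BINOL (20 mol%, enantiomer chosen for Re-face attack), Ti(Oi-Pr)4 (20 mol%), 4 Å MS, Et2O, −20 °C; then 1 M HCl, THF, 0 °C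
Reagents that add atoms: 1-(ethylsulfanyl)-1-(trimethylsilyloxy)ethene, C=C(O[Si](C)(C)C)SCC
Why: Catalytic asymmetric Mukaiyama aldol addition, in which the chiral BINOL–titanium Lewis acid directs the silyl ketene thioacetal to the Re face of the aldehyde to set the (R) carbinol, and silyl transfer avoids a free alkoxide next to the ortho acetates.

Step 8
Reactants: 8 3,5-bis(methoxymethoxy)-4-[(2S)-5-methyl-2-(prop-1-en-2-yl)hex-4-en-1-yl]phenol; 12 S-ethyl (3R)-3-hydroxy-3-[2,4,6-tris(acetyloxy)phenyl]propanethioate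
Product: 13 S-ethyl (3S)-3-{3,5-bis(methoxymethoxy)-4-[(2S)-5-methyl-2-(prop-1-en-2-yl)hex-4-en-1-yl]phenoxy}-3-[2,4,6-tris(acetyloxy)phenyl]propanethioate
Conditions: PPh3, DIAD, toluene, 0 °C to rt
Reagents that add atoms: none
Why: Mitsunobu etherification, in which the phenoxide displaces the oxyphosphonium group by SN2 with inversion (R to S), the electron-poor triacetoxyphenyl group disfavouring an SN1 pathway as in known aryl ether formations at 2,6-disubstituted electron-poor benzylic alcohols.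

Step 9
Reactants: 13 S-ethyl (3S)-3-{3,5-bis(methoxymethoxy)-4-[(2S)-5-methyl-2-(prop-1-en-2-yl)hex-4-en-1-yl]phenoxy}-3-[2,4,6-tris(acetyloxy)phenyl]propanethioate
Product: 14 (3S)-3-{3,5-bis(methoxymethoxy)-4-[(2S)-5-methyl-2-(prop-1-en-2-yl)hex-4-en-1-yl]phenoxy}-3-[2,4,6-tris(acetyloxy)phenyl]propanoic acid
Conditions: AgNO3, 2,6-lutidine, THF/H2O (4:1), rt
Reagents that add atoms: water, O
Why: Silver(I)-assisted thioester hydrolysis releases the acid under near-neutral conditions, so the aryl acetates, the MOM acetals and the base-sensitive β-aryloxy carbonyl unit should survive.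

Step 10
Reactants: 14 (3S)-3-{3,5-bis(methoxymethoxy)-4-[(2S)-5-methyl-2-(prop-1-en-2-yl)hex-4-en-1-yl]phenoxy}-3-[2,4,6-tris(acetyloxy)phenyl]propanoic acid
Product: 17 (2S)-5,7-bis(methoxymethoxy)-6-[(2S)-5-methyl-2-(prop-1-en-2-yl)hex-4-en-1-yl]-2-[2,4,6-tris(acetyloxy)phenyl]-2,3-dihydro-4H-chromen-4-one, via acid chloride 15 (not isolated), via acyl triflate 16 (not isolated)
Conditions: 1-chloro-N,N,2-trimethylprop-1-en-1-amine, CH2Cl2, 0 °C to rt; then AgOTf, 2,6-di-tert-butyl-4-methylpyridine, CH2Cl2, −78 to −20 °C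
Reagents that add atoms: none
Why: The acid is converted under neutral conditions into the acid chloride 15, and silver triflate turns this into the acyl triflate 16 (an acylium equivalent), which is attacked by an ortho carbon of ring A (ortho to O1 and to one MOM-oxy group, para to the other) to give a Wheland intermediate that loses its proton to the hindered pyridine. The closest known reaction type is the intramolecular Friedel–Crafts acylation of 3-aryloxypropanoic acids to chroman-4-ones, in its acyl triflate variant. The pyranone ring closes in a 6-exo mode at the acyl carbon, with the new C4–C4a bond as the ring-closing bond. No stereocentre is formed; C2 is not part of the reacting system and the electron-poor triacetoxyphenyl group suppresses ionisation of the C2–O1 bond, so the (S) configuration should be carried through. The regioselectivity needed (6- and not 8-lavandulyl) is secured by the substrate, because the two free positions of ring A are equivalent by the local symmetry about the O1–C8a···C6 axis. The chemoselectivity needed (ring A over ring B, the alkenes and the MOM acetals) rests on ring B being deactivated and geometrically out of reach, and on the buffered, acid-free medium at low temperature.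

Step 11
Reactants: 17 (2S)-5,7-bis(methoxymethoxy)-6-[(2S)-5-methyl-2-(prop-1-en-2-yl)hex-4-en-1-yl]-2-[2,4,6-tris(acetyloxy)phenyl]-2,3-dihydro-4H-chromen-4-one
Product: 18 (2S)-5,7-dihydroxy-6-[(2S)-5-methyl-2-(prop-1-en-2-yl)hex-4-en-1-yl]-2-(2,4,6-trihydroxyphenyl)-2,3-dihydro-4H-chromen-4-one
Conditions: 1.25 M HCl in MeOH, 0 °C to rt
Reagents that add atoms: none
Why: Acid-catalysed acetal exchange removes both MOM groups and acid-catalysed transesterification removes the three aryl acetates in one operation, without the base that would open the flavanone to a chalcone and scramble C2 and the 6/8 position of the side chain.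

**Compound list**

1 | (R)-lavandulol, (2R)-5-methyl-2-(prop-1-en-2-yl)hex-4-en-1-ol | C=C(C)[C@@H](CC=C(C)C)CO | starting material
2 | (2R)-1-iodo-5-methyl-2-(prop-1-en-2-yl)hex-4-ene | C=C(C)[C@@H](CC=C(C)C)CI | intermediate
3 | 2-bromoresorcinol (2-bromobenzene-1,3-diol) | Oc1cccc(O)c1Br | starting material
4 | 2-bromo-1,3-bis(methoxymethoxy)benzene | COCOc1cccc(OCOC)c1Br | intermediate
5 | 2-[4-bromo-3,5-bis(methoxymethoxy)phenyl]-4,4,5,5-tetramethyl-1,3,2-dioxaborolane | COCOc1cc(B2OC(C)(C)C(C)(C)O2)cc(OCOC)c1Br | intermediate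
6 | iodo[(2R)-5-methyl-2-(prop-1-en-2-yl)hex-4-en-1-yl]zinc (lavandulylzinc iodide) | C=C(C)[C@@H](CC=C(C)C)C[Zn]I | intermediate
7 | 2-{3,5-bis(methoxymethoxy)-4-[(2S)-5-methyl-2-(prop-1-en-2-yl)hex-4-en-1-yl]phenyl}-4,4,5,5-tetramethyl-1,3,2-dioxaborolane | C=C(C)[C@@H](CC=C(C)C)Cc1c(OCOC)cc(B2OC(C)(C)C(C)(C)O2)cc1OCOC | intermediate
8 | 3,5-bis(methoxymethoxy)-4-[(2S)-5-methyl-2-(prop-1-en-2-yl)hex-4-en-1-yl]phenol | C=C(C)[C@@H](CC=C(C)C)Cc1c(OCOC)cc(O)cc1OCOC | intermediate
9 | 2,4,6-trihydroxybenzaldehyde | O=Cc1c(O)cc(O)cc1O | starting material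
10 | 2-formylbenzene-1,3,5-triyl triacetate | CC(=O)Oc1cc(OC(C)=O)c(C=O)c(OC(C)=O)c1 | intermediate
11 | S-ethyl (3R)-3-[2,4,6-tris(acetyloxy)phenyl]-3-(trimethylsilyloxy)propanethioate | C[Si](C)(C)O[C@H](CC(=O)SCC)c1c(OC(C)=O)cc(OC(C)=O)cc1OC(C)=O | intermediate
12 | S-ethyl (3R)-3-hydroxy-3-[2,4,6-tris(acetyloxy)phenyl]propanethioate | O[C@H](CC(=O)SCC)c1c(OC(C)=O)cc(OC(C)=O)cc1OC(C)=O | intermediate
13 | S-ethyl (3S)-3-{3,5-bis(methoxymethoxy)-4-[(2S)-5-methyl-2-(prop-1-en-2-yl)hex-4-en-1-yl]phenoxy}-3-[2,4,6-tris(acetyloxy)phenyl]propanethioate | C=C(C)[C@@H](CC=C(C)C)Cc1c(OCOC)cc(O[C@@H](CC(=O)SCC)c2c(OC(C)=O)cc(OC(C)=O)cc2OC(C)=O)cc1OCOC | intermediate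
14 | (3S)-3-{3,5-bis(methoxymethoxy)-4-[(2S)-5-methyl-2-(prop-1-en-2-yl)hex-4-en-1-yl]phenoxy}-3-[2,4,6-tris(acetyloxy)phenyl]propanoic acid | C=C(C)[C@@H](CC=C(C)C)Cc1c(OCOC)cc(O[C@@H](CC(=O)O)c2c(OC(C)=O)cc(OC(C)=O)cc2OC(C)=O)cc1OCOC | intermediate
15 | (3S)-3-{3,5-bis(methoxymethoxy)-4-[(2S)-5-methyl-2-(prop-1-en-2-yl)hex-4-en-1-yl]phenoxy}-3-[2,4,6-tris(acetyloxy)phenyl]propanoyl chloride | C=C(C)[C@@H](CC=C(C)C)Cc1c(OCOC)cc(O[C@@H](CC(=O)Cl)c2c(OC(C)=O)cc(OC(C)=O)cc2OC(C)=O)cc1OCOC | intermediate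
16 | (3S)-3-{3,5-bis(methoxymethoxy)-4-[(2S)-5-methyl-2-(prop-1-en-2-yl)hex-4-en-1-yl]phenoxy}-3-[2,4,6-tris(acetyloxy)phenyl]propanoyl trifluoromethanesulfonate | C=C(C)[C@@H](CC=C(C)C)Cc1c(OCOC)cc(O[C@@H](CC(=O)OS(=O)(=O)C(F)(F)F)c2c(OC(C)=O)cc(OC(C)=O)cc2OC(C)=O)cc1OCOC | intermediate
17 | (2S)-5,7-bis(methoxymethoxy)-6-[(2S)-5-methyl-2-(prop-1-en-2-yl)hex-4-en-1-yl]-2-[2,4,6-tris(acetyloxy)phenyl]-2,3-dihydro-4H-chromen-4-one | C=C(C)[C@@H](CC=C(C)C)Cc1c(OCOC)cc2c(c1OCOC)C(=O)C[C@@H](c1c(OC(C)=O)cc(OC(C)=O)cc1OC(C)=O)O2 | intermediate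
18 | (2S)-5,7-dihydroxy-6-[(2S)-5-methyl-2-(prop-1-en-2-yl)hex-4-en-1-yl]-2-(2,4,6-trihydroxyphenyl)-2,3-dihydro-4H-chromen-4-one | C=C(C)[C@@H](CC=C(C)C)Cc1c(O)cc2c(c1O)C(=O)C[C@@H](c1c(O)cc(O)cc1O)O2 | target

**Count**

Total steps: 11. Longest linear sequence: 8 steps (steps 2, 3, 4, 5, 8, 9, 10, 11).

**Steps most likely to fail**

Step 8 (Mitsunobu etherification). The activated alcohol carries acidic hydrogens α to the thioester, so β-elimination of the oxyphosphonium intermediate to the cinnamoyl thioester may outrun the hindered SN2 displacement; participation of an ortho acetoxy group could also erode the inversion. The fallback sets out from 10 and 8 and comes back at 14, carrying C4 at the aldehyde oxidation level so that the carbinol has no acidic α-hydrogen. A Lewis-base-catalysed crossed aldol addition of trimethyl(vinyloxy)silane to 10 (SiCl4, chiral bisphosphoramide, CH2Cl2, −78 °C, methanol quench) should give (1R)-3,3-dimethoxy-1-[2,4,6-tris(acetyloxy)phenyl]propan-1-ol F1. Mitsunobu reaction of this alcohol with 8 (PPh3, DIAD, toluene) should give, with inversion, 2-[(1S)-1-{3,5-bis(methoxymethoxy)-4-[(2S)-5-methyl-2-(prop-1-en-2-yl)hex-4-en-1-yl]phenoxy}-3,3-dimethoxypropyl]benzene-1,3,5-triyl triacetate F2. Mild acetal hydrolysis (PPTS, acetone/H2O) should then give 2-[(1S)-1-{3,5-bis(methoxymethoxy)-4-[(2S)-5-methyl-2-(prop-1-en-2-yl)hex-4-en-1-yl]phenoxy}-3-oxopropyl]benzene-1,3,5-triyl triacetate F3, and Pinnick oxidation (NaClO2, NaH2PO4, 2-methyl-2-butene, t-BuOH/H2O) returns the acid 14.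

Step 10 (key ring closure). Adventitious acid or the strongly electrophilic acyl triflate may cause loss of MOM groups, cationic reactions of the side-chain alkenes, or intermolecular acylation instead of ring closure. The fallback sets out from 13 and comes back at 17, forming the same C4–C4a bond with reversed polarity and without any acid. Iodination of 13 with NIS (MeCN, 0 °C) at one of the two equivalent free positions of ring A should give S-ethyl (3S)-3-{2-iodo-3,5-bis(methoxymethoxy)-4-[(2S)-5-methyl-2-(prop-1-en-2-yl)hex-4-en-1-yl]phenoxy}-3-[2,4,6-tris(acetyloxy)phenyl]propanethioate F4. Cobalt-catalysed zinc insertion (Zn dust, CoBr2 cat., MeCN) should give the arylzinc iodide {2-[(1S)-3-(ethylsulfanyl)-3-oxo-1-[2,4,6-tris(acetyloxy)phenyl]propoxy]-4,6-bis(methoxymethoxy)-5-[(2S)-5-methyl-2-(prop-1-en-2-yl)hex-4-en-1-yl]phenyl}(iodo)zinc F5, which is not isolated. Intramolecular Fukuyama coupling with the thioester (PdCl2(PPh3)2, THF/toluene, rt) should then close the ring to 17.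

Step 11 (global deprotection). Once ring B is unmasked in acid, reversible heterolysis of the C2–O1 bond may epimerise C2, and the phenols flanking the side chain may add to the isopropenyl group. The fallback sets out from 17 and comes back at 18, separating the two deprotections so that ring B stays electron-poor while acid is present. Brief Lewis-acid/thiol cleavage of the MOM acetals (ZnBr2, n-PrSH, CH2Cl2, 0 °C) should give (2S)-5,7-dihydroxy-6-[(2S)-5-methyl-2-(prop-1-en-2-yl)hex-4-en-1-yl]-2-[2,4,6-tris(acetyloxy)phenyl]-2,3-dihydro-4H-chromen-4-one F6. Lipase-catalysed alcoholysis of the three aryl acetates at neutral pH (immobilised Candida antarctica lipase B, n-BuOH, MTBE, 30 °C) should then give 18.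

**Further compounds**

F1 | step 8 | (1R)-3,3-dimethoxy-1-[2,4,6-tris(acetyloxy)phenyl]propan-1-ol | O[C@H](CC(OC)OC)c1c(OC(C)=O)cc(OC(C)=O)cc1OC(C)=O
F2 | step 8 | 2-[(1S)-1-{3,5-bis(methoxymethoxy)-4-[(2S)-5-methyl-2-(prop-1-en-2-yl)hex-4-en-1-yl]phenoxy}-3,3-dimethoxypropyl]benzene-1,3,5-triyl triacetate | C=C(C)[C@@H](CC=C(C)C)Cc1c(OCOC)cc(O[C@@H](CC(OC)OC)c2c(OC(C)=O)cc(OC(C)=O)cc2OC(C)=O)cc1OCOC
F3 | step 8 | 2-[(1S)-1-{3,5-bis(methoxymethoxy)-4-[(2S)-5-methyl-2-(prop-1-en-2-yl)hex-4-en-1-yl]phenoxy}-3-oxopropyl]benzene-1,3,5-triyl triacetate | C=C(C)[C@@H](CC=C(C)C)Cc1c(OCOC)cc(O[C@@H](CC=O)c2c(OC(C)=O)cc(OC(C)=O)cc2OC(C)=O)cc1OCOC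
F4 | step 10 | S-ethyl (3S)-3-{2-iodo-3,5-bis(methoxymethoxy)-4-[(2S)-5-methyl-2-(prop-1-en-2-yl)hex-4-en-1-yl]phenoxy}-3-[2,4,6-tris(acetyloxy)phenyl]propanethioate | C=C(C)[C@@H](CC=C(C)C)Cc1c(OCOC)cc(O[C@@H](CC(=O)SCC)c2c(OC(C)=O)cc(OC(C)=O)cc2OC(C)=O)c(I)c1OCOC
F5 | step 10 | {2-[(1S)-3-(ethylsulfanyl)-3-oxo-1-[2,4,6-tris(acetyloxy)phenyl]propoxy]-4,6-bis(methoxymethoxy)-5-[(2S)-5-methyl-2-(prop-1-en-2-yl)hex-4-en-1-yl]phenyl}(iodo)zinc | C=C(C)[C@@H](CC=C(C)C)Cc1c(OCOC)cc(O[C@@H](CC(=O)SCC)c2c(OC(C)=O)cc(OC(C)=O)cc2OC(C)=O)c([Zn]I)c1OCOC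
F6 | step 11 | (2S)-5,7-dihydroxy-6-[(2S)-5-methyl-2-(prop-1-en-2-yl)hex-4-en-1-yl]-2-[2,4,6-tris(acetyloxy)phenyl]-2,3-dihydro-4H-chromen-4-one | C=C(C)[C@@H](CC=C(C)C)Cc1c(O)cc2c(c1O)C(=O)C[C@@H](c1c(OC(C)=O)cc(OC(C)=O)cc1OC(C)=O)O2
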